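**Retrosynthetic overview**
The strategy rests on C4 of the upper (epigallocatechin) C ring. It is a CH bonded to two phloroglucinol-type rings, at C4a of its own A ring and at C8 of the catechin A ring, so it is the carbon of an aldehyde that has been arylated twice.
Cutting C4–C8 and C4–C4a together gives benzylated (+)-catechin, whose three rings are bought intact, and an open-chain 2-benzyloxy-3-aryloxy-3-arylpropanal.
In that aldehyde the A ring is already attached through the O1–C2 aryl ether. This ether comes from SN2 opening of a cis-epoxide (gallate → Z-cinnamyl alcohol → Sharpless epoxidation) with 3,5-bis(benzyloxy)phenol made from phloroglucinol.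
Ring order: the upper A and B rings are bought as arenes. The upper C ring is the only ring built, and it closes last, in the same operation that joins the two flavan halves. One hydrogenolysis then removes ten benzyl groups.
Key step: step 16

Remark: the SMILES is read as upper unit 2R,3R,4R (2,3-cis, 3,4-trans, 4β) and lower unit 2R,3S. Any minor enantiomer left from step 6 becomes a diastereomer of 21 after coupling with enantiopure 18 and is removed there by chromatography.

Step 1
Reactants: 1 methyl gallate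
Product: 2 methyl 3,4,5-tris(benzyloxy)benzoate
Conditions: BnBr (3.6 equiv), K2CO3, DMF, 60 °C
Reagents that add atoms: benzyl bromide, BrCc1ccccc1
Why: Williamson etherification of the three acidic phenols, under which the methyl ester is inert to carbonate.

Step 2
Reactants: 2 methyl 3,4,5-tris(benzyloxy)benzoate
Product: 3 [3,4,5-tris(benzyloxy)phenyl]methanol
Conditions: LiAlH4, THF, 0 °C → rt; Fieser work-up
Reagents that add atoms: none
Why: Hydride reduction of an aryl ester to the benzylic alcohol, with the benzyl ethers untouched.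

Step 3
Reactants: 3 [3,4,5-tris(benzyloxy)phenyl]methanol
Product: 4 3,4,5-tris(benzyloxy)benzaldehyde
Conditions: TEMPO (10 mol %), PhI(OAc)2 (1.1 equiv), CH2Cl2, rt
Reagents that add atoms: none
Why: Oxoammonium (TEMPO/BAIB) oxidation of a benzylic alcohol stops at the aldehyde and tolerates electron-rich arenes.

Step 4
Reactants: 4 3,4,5-tris(benzyloxy)benzaldehyde
Product: 5 ethyl (Z)-3-[3,4,5-tris(benzyloxy)phenyl]prop-2-enoate
Conditions: ethyl (di-o-tolylphosphono)acetate, NaH, THF, −78 → 0 °C
Reagents that add atoms: ethyl 2-[bis(2-methylphenoxy)phosphoryl]acetate, CCOC(=O)CP(=O)(Oc1ccccc1C)Oc1ccccc1C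
Why: In the Ando variant of the Horner–Wadsworth–Emmons olefination the electron-poor diaryl phosphonate makes collapse of the first-formed adduct fast and irreversible, which with aromatic aldehydes should give the Z-enoate under kinetic control.

Step 5
Reactants: 5 ethyl (Z)-3-[3,4,5-tris(benzyloxy)phenyl]prop-2-enoate
Product: 6 (Z)-3-[3,4,5-tris(benzyloxy)phenyl]prop-2-en-1-ol
Conditions: DIBAL-H (2.5 equiv), CH2Cl2, −78 °C; Rochelle salt
Reagents that add atoms: none
Why: 1,2-Reduction of the enoate by DIBAL-H at low temperature keeps the Z geometry.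

Step 6
Reactants: 6 (Z)-3-[3,4,5-tris(benzyloxy)phenyl]prop-2-en-1-ol
Product: 7 [(2R,3S)-3-[3,4,5-tris(benzyloxy)phenyl]oxiran-2-yl]methanol (cis-epoxide)
Conditions: Ti(OiPr)4 (20 mol %), D-(−)-DET (26 mol %), t-BuOOH (anhydrous, 2 equiv), 4 Å MS, CH2Cl2, −20 °C
Reagents that add atoms: tert-butyl hydroperoxide, CC(C)(C)OO
Why: In the Sharpless asymmetric epoxidation the D-(−)-tartrate complex delivers oxygen suprafacially to the olefin face that gives the 2R,3S cis-epoxide, and because Z-aryl allylic alcohols are the slow and less selective substrate class, the material is enriched at the next stage.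

Step 7
Reactants: 7 [(2R,3S)-3-[3,4,5-tris(benzyloxy)phenyl]oxiran-2-yl]methanol
Product: 8 trityl ether of 7, (2R,3S)-2-[(trityloxy)methyl]-3-[3,4,5-tris(benzyloxy)phenyl]oxirane (cis)
Conditions: TrCl (1.2 equiv), Et3N, DMAP (cat.), CH2Cl2, rt; recrystallisation
Reagents that add atoms: trityl chloride, ClC(c1ccccc1)(c1ccccc1)c1ccccc1
Why: Tritylation of the primary alcohol removes the free hydroxyl that would start a Payne rearrangement under the base of step 11, gives a group that cannot migrate in step 12, and should give a crystalline solid for enantiomeric enrichment.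

Step 8
Reactants: 9 phloroglucinol
Product: 10 benzene-1,3,5-triyl triacetate
Conditions: Ac2O, pyridine, rt
Reagents that add atoms: acetic anhydride, CC(=O)OC(C)=O
Why: Peracetylation masks the phenols so that no free phloroglucinol polyanion, which is prone to C-alkylation, is present in step 9.

Step 9
Reactants: 10 benzene-1,3,5-triyl triacetate
Product: 11 1,3,5-tris(benzyloxy)benzene
Conditions: BnCl (3.6 equiv), NaH (7 equiv), H2O (3.3 equiv, added slowly), DMF, 0 °C → rt
Reagents that add atoms: benzyl chloride, ClCc1ccccc1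
Why: In this deacetylative Williamson benzylation, hydroxide formed slowly in the flask frees one phenoxide at a time and each is O-benzylated at once, which should suppress C-benzylation.

Step 10
Reactants: 11 1,3,5-tris(benzyloxy)benzene
Product: 12 3,5-bis(benzyloxy)phenol
Conditions: NaSEt (1.5 equiv), DMF, 140 °C; then 1 M HCl
Reagents that add atoms: none
Why: Thiolate SN2 dealkylation at a benzylic carbon stops after one cleavage because the resulting phenoxide makes the other two aryloxides poorer leaving groups.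

Step 11
Reactants: 8 trityl ether of the cis-epoxy alcohol; 12 3,5-bis(benzyloxy)phenol
Product: 13 (1R,2R)-1-[3,5-bis(benzyloxy)phenoxy]-1-[3,4,5-tris(benzyloxy)phenyl]-3-(trityloxy)propan-2-ol (the threo 1,2-diol as its 1-O-trityl ether)
Conditions: 12 (2 equiv), Cs2CO3 (0.5 equiv), DMF, 90–100 °C
Reagents that add atoms: none
Why: In this SN2 opening of a 3-arylglycidyl ether by a phenoxide the benzylic carbon is electronically favoured and the neighbouring carbon is retarded by the trityloxymethyl group, so inversion should turn the S benzylic carbon into the R aryl ether (future C2, O1–C2 bond) and leave the carbinol carbon (future C3) untouched, giving the threo pattern of a 2,3-cis flavan, while the near-neutral net electronic effect of the 3,4,5-trialkoxyphenyl ring disfavours SN1 leakage and caesium phenoxide in DMF favours O- over C-alkylation.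

Step 12
Reactants: 13 threo secondary alcohol
Product: 14 (1R,2R)-2-O-benzyl ether of 13
Conditions: NaH (1.5 equiv), BnBr (1.5 equiv), Bu4NI (10 mol %), DMF, 0 °C → rt
Reagents that add atoms: benzyl bromide, BrCc1ccccc1
Why: Williamson benzylation of the secondary alkoxide, in which the neighbouring trityl ether, unlike a silyl ether, cannot migrate to the alkoxide.

Step 13
Reactants: 14 benzyl trityl diether
Product: 15 (2R,3R)-2-(benzyloxy)-3-[3,5-bis(benzyloxy)phenoxy]-3-[3,4,5-tris(benzyloxy)phenyl]propan-1-ol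
Conditions: p-TsOH·H2O (10 mol %), MeOH–CH2Cl2 (1:1), rt
Reagents that add atoms: none
Why: Acid-catalysed SN1 methanolysis of the trityl ether is far faster than ionisation of the benzyl ethers or of the benzylic aryl ether, and methanol traps the trityl cation.

Step 14
Reactants: 15 primary alcohol
Product: 16 (2S,3R)-2-(benzyloxy)-3-[3,5-bis(benzyloxy)phenoxy]-3-[3,4,5-tris(benzyloxy)phenyl]propanal
Conditions: Dess–Martin periodinane (1.3 equiv), NaHCO3 (5 equiv), CH2Cl2, 0 °C → rt; short silica plug, used at once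
Reagents that add atoms: none
Why: Buffered Dess–Martin oxidation is near neutral, so epimerisation at the α-carbon (future C3; the descriptor changes to S only through CIP ranking) and E1cB loss of the β-aryloxide should be avoided.

Step 15
Reactants: 17 (+)-catechin
Product: 18 5,7,3',4'-tetra-O-benzyl-(+)-catechin (2R,3S)
Conditions: BnBr (4.3 equiv), K2CO3, DMF, Ar, 0 °C → rt
Reagents that add atoms: benzyl bromide, BrCc1ccccc1
Why: Under carbonate only the four phenols are ionised, so this Williamson etherification leaves the C3 alcohol free, and low temperature under argon guards C2 against epimerisation.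

Step 16
Reactants: 16 open-chain aldehyde; 18 5,7,3',4'-tetra-O-benzyl-(+)-catechin
Product: 21 deca-O-benzyl epigallocatechin-(4β→8)-catechin, via flavan-4-ol 19 (not isolated), via C4 cation 20 (not isolated)
Conditions: 18 (4 equiv), BF3·OEt2 (0.5 equiv), 4 Å MS, CH2Cl2, −78 °C, slow addition of 16, then −78 → −20 °C; Et3N quench; excess 18 recovered
Reagents that add atoms: none
Why: Proposed new method: BF3 activates the aldehyde of 16 and one of the two equivalent ring carbons ortho to the aryl ether oxygen attacks it in an intramolecular Friedel–Crafts hydroxyalkylation (6-exo-trig at the carbonyl carbon), which forms C4–C4a, closes the upper pyran C ring and gives flavan-4-ol 19. The C4–O bond of 19 is benzylic to a ring with ortho and para oxygen donors, so it ionises under the same acid to the quinone-methide-like cation 20, which C8 of 18 captures to form the C4–C8 interflavan bond with water as the only by-product; if 18 adds to the aldehyde first, that carbinol ionises and the tethered ring closes the same six-membered ring, so both orders lead to 21. The closest known reaction types are the acid-catalysed double arylation of aldehydes by electron-rich arenes (triarylmethane and Lindsey-type condensations) and, for the second half, the Lewis acid coupling of benzylated flavan-4-ols or 4-alkoxyflavans with 18; new is the use of one tethered and one free arene on a single aldehyde carbon. C2 and C3 are carried in from 16, and the only new stereocentre, C4, is set when 18 meets planar 20: with the B ring equatorial the C3 benzyloxy group stands axial on the α face, so the nucleophile should come from the β face and the aryl group should end quasi-axial and 3,4-trans (4R), which also avoids peri strain with the C5 benzyloxy group. The step needs ring closure ahead of a second intermolecular arylation, reaction of the A ring and not the B ring of 16, attack at C8 and not C6 of 18, and no oligomerisation. These are secured by the entropic advantage of the six-membered closure, by three ortho/para oxygens at the A-ring carbon against two at the B-ring carbon (whose closure would give a strained indanol), by the known C8 preference of 5,7-di-O-benzylcatechin, and by slow addition of 16 to an excess of 18.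

Step 17
Reactants: 21 deca-O-benzyl epigallocatechin-(4β→8)-catechin
Product: 22 epigallocatechin-(4β→8)-catechin (CNP0225927.1)
Conditions: H2 (1 atm), 20 % Pd(OH)2/C, THF–MeOH–H2O, rt; filtration under Ar, lyophilisation
Reagents that add atoms: none
Why: Neutral catalytic hydrogenolysis with Pearlman's catalyst cleaves all ten benzyl ethers, while the ring C2–O1 bonds and the C4–C8 bond of this compound class survive and no stereocentre is touched.

**Compound list**
1 | methyl gallate | COC(=O)c1cc(O)c(O)c(O)c1 | starting material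
2 | methyl 3,4,5-tris(benzyloxy)benzoate | COC(=O)c1cc(OCc2ccccc2)c(OCc2ccccc2)c(OCc2ccccc2)c1 | intermediate
3 | [3,4,5-tris(benzyloxy)phenyl]methanol | OCc1cc(OCc2ccccc2)c(OCc2ccccc2)c(OCc2ccccc2)c1 | intermediate
4 | 3,4,5-tris(benzyloxy)benzaldehyde | O=Cc1cc(OCc2ccccc2)c(OCc2ccccc2)c(OCc2ccccc2)c1 | intermediate
5 | ethyl (Z)-3-[3,4,5-tris(benzyloxy)phenyl]prop-2-enoate | CCOC(=O)/C=C\c1cc(OCc2ccccc2)c(OCc2ccccc2)c(OCc2ccccc2)c1 | intermediate
6 | (Z)-3-[3,4,5-tris(benzyloxy)phenyl]prop-2-en-1-ol | OC/C=C\c1cc(OCc2ccccc2)c(OCc2ccccc2)c(OCc2ccccc2)c1 | intermediate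
7 | [(2R,3S)-3-[3,4,5-tris(benzyloxy)phenyl]oxiran-2-yl]methanol | C(c1ccccc1)Oc1cc(cc(OCc2ccccc2)c1OCc1ccccc1)[C@@H]1O[C@@H]1CO | intermediate
8 | (2R,3S)-2-[(trityloxy)methyl]-3-[3,4,5-tris(benzyloxy)phenyl]oxirane | C(c1ccccc1)Oc1cc(cc(OCc2ccccc2)c1OCc1ccccc1)[C@@H]1O[C@@H]1COC(c1ccccc1)(c1ccccc1)c1ccccc1 | intermediate
9 | phloroglucinol | Oc1cc(O)cc(O)c1 | starting material
10 | benzene-1,3,5-triyl triacetate | CC(=O)Oc1cc(OC(C)=O)cc(OC(C)=O)c1 | intermediate
11 | 1,3,5-tris(benzyloxy)benzene | C(c1ccccc1)Oc1cc(OCc2ccccc2)cc(OCc2ccccc2)c1 | intermediate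
12 | 3,5-bis(benzyloxy)phenol | Oc1cc(OCc2ccccc2)cc(OCc2ccccc2)c1 | intermediate
13 | (1R,2R)-1-[3,5-bis(benzyloxy)phenoxy]-1-[3,4,5-tris(benzyloxy)phenyl]-3-(trityloxy)propan-2-ol | C(c1ccccc1)Oc1cc(OCc2ccccc2)cc(c1)O[C@H](c1cc(OCc2ccccc2)c(OCc2ccccc2)c(OCc2ccccc2)c1)[C@H](O)COC(c1ccccc1)(c1ccccc1)c1ccccc1 | intermediate
14 | (1R,2R)-2-O-benzyl ether of 13 | C(c1ccccc1)Oc1cc(OCc2ccccc2)cc(c1)O[C@H](c1cc(OCc2ccccc2)c(OCc2ccccc2)c(OCc2ccccc2)c1)[C@H](OCc1ccccc1)COC(c1ccccc1)(c1ccccc1)c1ccccc1 | intermediate
15 | (2R,3R)-2-(benzyloxy)-3-[3,5-bis(benzyloxy)phenoxy]-3-[3,4,5-tris(benzyloxy)phenyl]propan-1-ol | C(c1ccccc1)Oc1cc(OCc2ccccc2)cc(c1)O[C@H](c1cc(OCc2ccccc2)c(OCc2ccccc2)c(OCc2ccccc2)c1)[C@H](OCc1ccccc1)CO | intermediate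
16 | (2S,3R)-2-(benzyloxy)-3-[3,5-bis(benzyloxy)phenoxy]-3-[3,4,5-tris(benzyloxy)phenyl]propanal | C(c1ccccc1)Oc1cc(OCc2ccccc2)cc(c1)O[C@H](c1cc(OCc2ccccc2)c(OCc2ccccc2)c(OCc2ccccc2)c1)[C@H](OCc1ccccc1)C=O | intermediate
17 | (+)-catechin | c1c(O)cc(O)c2c1O[C@H](c1ccc(O)c(O)c1)[C@@H](O)C2 | starting material
18 | 5,7,3',4'-tetra-O-benzyl-(+)-catechin | c1c(OCc3ccccc3)cc(OCc3ccccc3)c2c1O[C@H](c1ccc(OCc3ccccc3)c(OCc3ccccc3)c1)[C@@H](O)C2 | intermediate
19 | (2R,3R)-3,5,7-tris(benzyloxy)-2-[3,4,5-tris(benzyloxy)phenyl]chroman-4-ol, 2,3-cis, C4 undefined | C(c3ccccc3)Oc1cc(OCc3ccccc3)c2c(c1)O[C@H](c1cc(OCc3ccccc3)c(OCc3ccccc3)c(OCc3ccccc3)c1)[C@H](OCc1ccccc1)C2O | intermediate (not isolated)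
20 | C4 carbocation from 19 (A-ring-stabilised, quinone-methide-like) | C(c3ccccc3)Oc1cc(OCc3ccccc3)c2c(c1)O[C@H](c1cc(OCc3ccccc3)c(OCc3ccccc3)c(OCc3ccccc3)c1)[C@H](OCc1ccccc1)[CH+]2 | intermediate (not isolated)
21 | 3,5,7,3',4',5'-hexa-O-benzylepigallocatechin-(4β→8)-5,7,3',4'-tetra-O-benzylcatechin (upper 2R,3R,4R; lower 2R,3S) | C(c3ccccc3)Oc1cc(OCc3ccccc3)c2c(c1)O[C@H](c1cc(OCc3ccccc3)c(OCc3ccccc3)c(OCc3ccccc3)c1)[C@H](OCc1ccccc1)[C@H]2c1c(OCc3ccccc3)cc(OCc3ccccc3)c2c1O[C@H](c1ccc(OCc3ccccc3)c(OCc3ccccc3)c1)[C@@H](O)C2 | intermediate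
22 | epigallocatechin-(4β→8)-catechin (CNP0225927.1) | Oc1cc(O)c2c(c1)O[C@H](c1cc(O)c(O)c(O)c1)[C@H](O)[C@H]2c1c(O)cc(O)c2c1O[C@H](c1ccc(O)c(O)c1)[C@@H](O)C2 | target

**Total step count:** 17. **Longest linear sequence:** 13 (steps 1–7, 11–14, 16, 17).

**Steps most likely to fail**

1. Step 16.
   - What may go wrong: the activated α-benzyloxy-β-aryloxy aldehyde may enolise or lose the aryloxide by β-elimination before it cyclises. A second molecule of 18 may trap the first carbinol faster than the tethered ring does. Product-derived nucleophiles may start oligomerisation, and facial selectivity may erode if the order of the two arylations changes.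
   - Fallback (known chemistry): it sets out from 18 and comes back at 21. Purchased (−)-epigallocatechin F1 is benzylated on its five phenols (BnBr, K2CO3, DMF) to 5,7,3',4',5'-penta-O-benzylepigallocatechin F2. O3 is then benzylated (NaH, BnBr, DMF) to 3,5,7,3',4',5'-hexa-O-benzylepigallocatechin F3. DDQ oxidation at C4 in the presence of 2-ethoxyethanol gives the 4β-(2-ethoxyethoxy)flavan F4, the standard C4 electrophile. F4 is coupled with an excess of 18 under TMSOTf in CH2Cl2 at −78 °C to give 21.

2. Step 11.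
   - What may go wrong: the hindered cis-epoxide may open slowly, attack may compete at the non-benzylic carbon, the ambident phenoxide may C-alkylate, and partial ionisation may leak configuration at the benzylic carbon.
   - Fallback: it sets out from 4 and comes back at 13. It uses the more reactive and more selectively made trans-epoxide and corrects C2 of the chain afterwards.
   - E-selective Horner–Wadsworth–Emmons olefination (triethyl phosphonoacetate, NaH) gives the ethyl (E)-cinnamate F5, and DIBAL-H gives the (E)-allylic alcohol F6.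
   - Sharpless epoxidation with L-(+)-DIPT gives the (2S,3S)-trans-epoxy alcohol F7. Opening with 12 in aqueous NaOH–dioxane, the well-precedented case of a trans-3-arylglycidol, gives the erythro (2S,3R)-diol F8.
   - Tritylation of the primary alcohol gives the erythro trityl ether F9. Mitsunobu inversion of the secondary alcohol (4-nitrobenzoic acid, PPh3, DIAD) gives the (1R,2R)-4-nitrobenzoate F10, and K2CO3 in MeOH releases 13.

3. Step 6.
   - What may go wrong: turnover may be slow and enantioselectivity modest with a Z-aryl allylic alcohol, and titanium may open the product epoxide during the long reaction time.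
   - Fallback: it sets out from 5 and comes back at 7. Jacobsen–Katsuki epoxidation of the Z-enoate with the (S,S)-Mn(salen) catalyst, NaOCl and 4-phenylpyridine N-oxide, a method tuned to cis-disubstituted conjugated olefins, gives the ethyl (2S,3S)-cis-glycidate F11. Chemoselective reduction of its ester with NaBH4 in EtOH at 0 °C gives 7.

**Further compounds**
F1 | step 16 | (−)-epigallocatechin (purchased) | Oc1cc(O)c2c(c1)O[C@H](c1cc(O)c(O)c(O)c1)[C@H](O)C2
F2 | step 16 | 5,7,3',4',5'-penta-O-benzyl-(−)-epigallocatechin | C(c3ccccc3)Oc1cc(OCc3ccccc3)c2c(c1)O[C@H](c1cc(OCc3ccccc3)c(OCc3ccccc3)c(OCc3ccccc3)c1)[C@H](O)C2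
F3 | step 16 | 3,5,7,3',4',5'-hexa-O-benzyl-(−)-epigallocatechin | C(c3ccccc3)Oc1cc(OCc3ccccc3)c2c(c1)O[C@H](c1cc(OCc3ccccc3)c(OCc3ccccc3)c(OCc3ccccc3)c1)[C@H](OCc1ccccc1)C2
F4 | step 16 | 4β-(2-ethoxyethoxy)-3,5,7,3',4',5'-hexa-O-benzylepigallocatechin | C(c3ccccc3)Oc1cc(OCc3ccccc3)c2c(c1)O[C@H](c1cc(OCc3ccccc3)c(OCc3ccccc3)c(OCc3ccccc3)c1)[C@H](OCc1ccccc1)[C@H]2OCCOCC
F5 | step 11 | ethyl (E)-3-[3,4,5-tris(benzyloxy)phenyl]prop-2-enoate | CCOC(=O)/C=C/c1cc(OCc2ccccc2)c(OCc2ccccc2)c(OCc2ccccc2)c1
F6 | step 11 | (E)-3-[3,4,5-tris(benzyloxy)phenyl]prop-2-en-1-ol | OC/C=C/c1cc(OCc2ccccc2)c(OCc2ccccc2)c(OCc2ccccc2)c1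
F7 | step 11 | [(2S,3S)-3-[3,4,5-tris(benzyloxy)phenyl]oxiran-2-yl]methanol (trans) | C(c1ccccc1)Oc1cc(cc(OCc2ccccc2)c1OCc1ccccc1)[C@@H]1O[C@H]1CO
F8 | step 11 | (2S,3R)-3-[3,5-bis(benzyloxy)phenoxy]-3-[3,4,5-tris(benzyloxy)phenyl]propane-1,2-diol (erythro) | C(c1ccccc1)Oc1cc(OCc2ccccc2)cc(c1)O[C@H](c1cc(OCc2ccccc2)c(OCc2ccccc2)c(OCc2ccccc2)c1)[C@@H](O)CO
F9 | step 11 | (1R,2S)-1-[3,5-bis(benzyloxy)phenoxy]-1-[3,4,5-tris(benzyloxy)phenyl]-3-(trityloxy)propan-2-ol | C(c1ccccc1)Oc1cc(OCc2ccccc2)cc(c1)O[C@H](c1cc(OCc2ccccc2)c(OCc2ccccc2)c(OCc2ccccc2)c1)[C@@H](O)COC(c1ccccc1)(c1ccccc1)c1ccccc1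
F10 | step 11 | (1R,2R)-1-[3,5-bis(benzyloxy)phenoxy]-1-[3,4,5-tris(benzyloxy)phenyl]-3-(trityloxy)propan-2-yl 4-nitrobenzoate | C(c1ccccc1)Oc1cc(OCc2ccccc2)cc(c1)O[C@H](c1cc(OCc2ccccc2)c(OCc2ccccc2)c(OCc2ccccc2)c1)[C@H](OC(=O)c1ccc(cc1)[N+](=O)[O-])COC(c1ccccc1)(c1ccccc1)c1ccccc1
F11 | step 6 | ethyl (2S,3S)-3-[3,4,5-tris(benzyloxy)phenyl]oxirane-2-carboxylate (cis) | C(c1ccccc1)Oc1cc(cc(OCc2ccccc2)c1OCc1ccccc1)[C@@H]1O[C@@H]1C(=O)OCC
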